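## Retrosynthetic overview

1. The target has every unit 2R,3R and every link 3,4-trans. The last operation is one hydrogenolysis of 23 benzyl ethers and one C8–Br cap.
2. Enabling feature: C4 of ring C of the uppermost unit is a methine bonded to two phloroglucinol-type ring carbons. These are C4a of its own ring A (ortho to O1) and C8 of ring A of the second unit. C4 is therefore a latent aldehyde carbon, and C4–C4a and C4–C8 are cut together.
3. Key step: an acyclic aryl ether dimethyl acetal (O1–C2–C3–C4 chain) and the benzylated trimer react in one Lewis acid operation. This closes ring C, forms the third interflavan bond and sets C4.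
4. In the acyclic precursor, C2 and C3 come from an Evans syn glycolate aldol and O1–C8a from an SNAr with retention at C2. The trimer comes from two 4β→8 couplings of benzylated natural monomers.
5. Ring order: all aromatic rings and the three lower rings C are bought closed. Ring C of the top unit is the only ring built, and it is closed last.

Key step: step 15

Assumption: flavan numbering (O1, C2, C3, C4, C4a, C5 to C8, C8a; rings A, B, C) is used for every unit and also for the acyclic precursors of the top unit. Intermediate 24 is drawn as its 4β epimer, because both C4 epimers would ionise to the same cation. Compounds 1, 3, 6, 10, 13, 14 and 16 are taken as commercial.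

## Route

Step 1
Reactants: 1 (−)-epicatechin
Product: 2 5,7,3',4'-tetra-O-benzyl-(−)-epicatechin (2R,3R; 3-OH free)
Conditions: BnBr (4.4 equiv), K2CO3, DMF, Ar, 0 °C to rt
Reagents that add atoms: benzyl bromide, BrCc1ccccc1
Why: Williamson etherification, in which the weak base deprotonates only the four phenols and not the secondary 3-OH, so C2 and C3 of the natural product are carried through unchanged.

Step 2
Reactants: 3 (−)-epigallocatechin
Product: 4 5,7,3',4',5'-penta-O-benzyl-(−)-epigallocatechin (2R,3R; 3-OH free)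
Conditions: BnBr (5.5 equiv), K2CO3, DMF, Ar, 0 °C to rt
Reagents that add atoms: benzyl bromide, BrCc1ccccc1
Why: Williamson etherification of the five phenols under exclusion of air, which protects the oxidation-prone pyrogallol ring and leaves the 3-OH and both stereocentres untouched.

Step 3
Reactants: 4 penta-O-benzyl-epigallocatechin
Product: 5 4β-(2-ethoxyethoxy)-5,7,3',4',5'-penta-O-benzyl-epigallocatechin (2,3-cis, 3,4-trans)
Conditions: DDQ, 2-ethoxyethanol, CH2Cl2, rt
Reagents that add atoms: 2-ethoxyethanol, CCOCCO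
Why: DDQ benzylic C–H oxidation, in which hydride abstraction at C4 gives the cation stabilised by ring A and the alcohol should trap it from the β face, anti to the α-oriented 2-aryl and 3-OH groups.

Step 4
Reactants: 5 4β-(2-ethoxyethoxy)-penta-O-benzyl-epigallocatechin; 6 3,4,5-tris(benzyloxy)benzoic acid
Product: 7 4β-(2-ethoxyethoxy)-5,7,3',4',5'-penta-O-benzyl-3-O-[3,4,5-tris(benzyloxy)benzoyl]epigallocatechin
Conditions: DCC, DMAP, CH2Cl2, rt
Reagents that add atoms: none
Why: Steglich esterification of the only free hydroxyl group, which breaks no bond at a stereocentre.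

Step 5
Reactants: 7 galloylated 4-alkoxy electrophile; 2 tetra-O-benzyl-epicatechin (3 equiv, excess recovered)
Product: 8 [5,7,3',4',5'-penta-O-benzyl-3-O-(tri-O-benzylgalloyl)epigallocatechin]-(4β→8)-[5,7,3',4'-tetra-O-benzylepicatechin]
Conditions: TMSOTf (10 mol %), CH2Cl2, −78 °C
Reagents that add atoms: none
Why: Lewis-acid Friedel–Crafts 4→8 flavanyl coupling, in which the C4 cation is shielded on its α face by the 2-aryl group and the participating 3-O-galloyl group, so C8 of 2 (its most accessible ring A carbon) should add from the β face to give the 3,4-trans link.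

Step 6
Reactants: 5 4β-(2-ethoxyethoxy)-penta-O-benzyl-epigallocatechin (added slowly); 8 benzylated dimer (2 equiv, excess recovered)
Product: 9 [penta-O-benzylepigallocatechin]-(4β→8)-[penta-O-benzyl-3-O-(tri-O-benzylgalloyl)epigallocatechin]-(4β→8)-[tetra-O-benzylepicatechin]
Conditions: TMSOTf (10 mol %), CH2Cl2, −78 to −40 °C
Reagents that add atoms: none
Why: the same Friedel–Crafts 4→8 coupling, in which C8 of the upper unit of 8 is the only unhindered phloroglucinol-type carbon and the α face of the epi-configured cation is blocked by the 2-aryl and 3-OH groups, so the new C4 should be 4β.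

Step 7
Reactants: 10 1,3,5-trifluorobenzene
Product: 11 1,3-bis(benzyloxy)-5-fluorobenzene
Conditions: BnOH (2.1 equiv), NaH, DMF, 0 to 60 °C
Reagents that add atoms: benzyl alcohol, OCc1ccccc1
Why: twofold SNAr, in which each fluorine is activated inductively by its meta halogens and each alkoxy group introduced slows the next substitution, so stoichiometry and temperature should stop the reaction at the disubstituted stage.

Step 8
Reactants: 11 1,3-bis(benzyloxy)-5-fluorobenzene
Product: 12 1,5-bis(benzyloxy)-2-bromo-3-fluorobenzene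
Conditions: NBS (1.0 equiv), MeCN, 0 °C, dark
Reagents that add atoms: N-bromosuccinimide, O=C1CCC(=O)N1Br
Why: electrophilic aromatic bromination, which should prefer the carbon between F and OBn (ortho and para to the two benzyloxy groups, next to the small fluorine) over the carbon crowded between two benzyloxy groups.

Step 9
Reactants: 13 (S)-4-benzyloxazolidin-2-one; 14 (benzyloxy)acetyl chloride
Product: 15 (S)-4-benzyl-3-[(benzyloxy)acetyl]oxazolidin-2-one
Conditions: n-BuLi, THF, −78 °C; then 14, −78 to 0 °C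
Reagents that add atoms: none
Why: N-acylation of the lithiated oxazolidinone with an acid chloride, a standard way to load the auxiliary.

Step 10
Reactants: 15 glycolyl imide; 16 3,4,5-tris(benzyloxy)benzaldehyde
Product: 19 (S)-4-benzyl-3-{(2S,3R)-2-(benzyloxy)-3-hydroxy-3-[3,4,5-tris(benzyloxy)phenyl]propanoyl}oxazolidin-2-one, via boron enolate 17 (not isolated), via boron aldolate 18 (not isolated)
Conditions: Bu2BOTf, Et3N, CH2Cl2, −78 to 0 °C; 16, −78 to 0 °C; then pH 7 buffer, MeOH, 30% H2O2, 0 °C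
Reagents that add atoms: none
Why: Evans syn aldol, in which the (Z)-boron enolate reacts through a closed Zimmerman–Traxler chair on the face left open by the benzyl group of the auxiliary, setting the future C3 (OBn) and C2 (OH) together as the (2S,3R) syn pair that corresponds to 2R,3R-cis in the flavan.

Step 11
Reactants: 19 syn aldol adduct
Product: 20 (2S,3R)-2-(benzyloxy)-3-hydroxy-N-methoxy-N-methyl-3-[3,4,5-tris(benzyloxy)phenyl]propanamide
Conditions: MeNH(OMe)·HCl, AlMe3, CH2Cl2, −20 °C to rt
Reagents that add atoms: N,O-dimethylhydroxylamine hydrochloride, CNOC.Cl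
Why: aluminium amide transamidation to the Weinreb amide, assisted by the free β-hydroxyl group, which releases the auxiliary without touching either stereocentre.

Step 12
Reactants: 20 Weinreb amide
Product: 21 (2S,3R)-2-(benzyloxy)-3-hydroxy-3-[3,4,5-tris(benzyloxy)phenyl]propanal (used crude)
Conditions: i-Bu2AlH (2.5 equiv), THF, −78 °C; aqueous Rochelle salt
Reagents that add atoms: none
Why: Weinreb amide reduction, in which the chelated tetrahedral intermediate prevents over-reduction and the low temperature should prevent epimerisation at the α-carbon and retro-aldol cleavage.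

Step 13
Reactants: 21 hydroxy aldehyde
Product: 22 (1R,2S)-2-(benzyloxy)-3,3-dimethoxy-1-[3,4,5-tris(benzyloxy)phenyl]propan-1-ol
Conditions: HC(OMe)3, PPTS (10 mol %), MeOH, rt
Reagents that add atoms: trimethyl orthoformate, COC(OC)OC
Why: acid-catalysed acetalisation with the orthoformate as water scavenger, in which the mild acid should leave the benzylic alcohol intact, freezing C4 at the aldehyde level in a base-stable and configurationally safe form.

Step 14
Reactants: 22 hydroxy acetal; 12 1,5-bis(benzyloxy)-2-bromo-3-fluorobenzene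
Product: 23 (1R,2S)-2-(benzyloxy)-1-[3,5-bis(benzyloxy)-2-bromophenoxy]-3,3-dimethoxy-1-[3,4,5-tris(benzyloxy)phenyl]propane
Conditions: KN(SiMe3)2 (1.0 equiv), THF, 0 °C; then 12, DMPU, 60 °C
Reagents that add atoms: none
Why: SNAr of the potassium alkoxide on the fluoroarene (activated by the ortho bromine and the two meta alkoxy groups), which forms O1–C8a without breaking the carbinol C–O bond, so C2 is retained and the syn (future 2,3-cis) relationship is kept.

Step 15
Reactants: 23 aryl ether dimethyl acetal (added slowly); 9 benzylated trimer (1.0 equiv)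
Product: 25 protected 8-bromo tetramer, via 4-methoxyflavan 24 (not isolated)
Conditions: BF3·OEt2 (0.5 equiv), 4 Å MS, CH2Cl2, −78 to −20 °C
Reagents that add atoms: none
Why: Proposed new method: BF3 ionises one methoxy group of acetal 23 to the C4 oxocarbenium ion, the only free ortho carbon of the tethered ring A attacks it (C4–C4a) to give 4-methoxyflavan 24, and a second ionisation gives the C4 benzylic cation, stabilised by O1 and the 5- and 7-benzyloxy groups, which C8 of the uppermost unit of 9 captures (C4–C8), so one acetal carbon is arylated by two different arenes in one flask (should 9 add first, closure of the resulting cation onto ring A leads to the same product). The closest known reaction types are the Lewis-acid cyclisation of 3-aryloxypropanal acetals to 4-alkoxychromans and the BF3·OEt2- or TMSOTf-mediated 4→8 coupling of 8-bromo-4-alkoxyflavan-3-ol ethers with benzylated flavan-3-ols, and what is new is their merger starting from an acyclic precursor. Ring C closes in the 6-exo-trig mode at the oxocarbenium carbon, with the attacking arene π bond lying inside the new ring. C4, the only new stereocentre, is under substrate control: the 2-aryl and 3-benzyloxy groups both occupy the α face of the half-chair cation, so the bulky nucleophile should enter from the β face (3,4-trans, 2,4-trans), as in couplings of the epi series. The step needs chemoselectivity among several ring A type nucleophiles and site selectivity within 9: the bromine blocks the second ortho position and deactivates ring A of 23, 24 and 25 so that it reacts only intramolecularly (no self-condensation, no growth beyond the tetramer), six-ring closure onto the trioxygenated ring A should outrun five-ring closure onto ring B, and in 9 only C8 of the top unit is an unhindered phloroglucinol-type carbon, since every C6 lies between two benzyloxy groups.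

Step 16
Reactants: 25 protected 8-bromo tetramer
Product: 26 CNP0305998.1
Conditions: H2 (1 atm), Pd(OH)2/C, NaOAc (1.5 equiv), THF/MeOH/H2O, rt
Reagents that add atoms: none
Why: heterogeneous hydrogenolysis, which should cleave all 23 benzyl ethers and hydrodebrominate C8 in the same operation while NaOAc buffers the HBr, leaving the gallate ester, the three interflavan bonds and all eleven stereocentres untouched.

## Compound list

1 | (−)-epicatechin | O[C@@H]1Cc2c(O)cc(O)cc2O[C@@H]1c1ccc(O)c(O)c1 | starting material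
2 | 5,7,3',4'-tetra-O-benzyl-(−)-epicatechin | O[C@@H]1Cc2c(OCc3ccccc3)cc(OCc3ccccc3)cc2O[C@@H]1c1ccc(OCc2ccccc2)c(OCc2ccccc2)c1 | intermediate
3 | (−)-epigallocatechin | O[C@@H]1Cc2c(O)cc(O)cc2O[C@@H]1c1cc(O)c(O)c(O)c1 | starting material
4 | 5,7,3',4',5'-penta-O-benzyl-(−)-epigallocatechin | O[C@@H]1Cc2c(OCc3ccccc3)cc(OCc3ccccc3)cc2O[C@@H]1c1cc(OCc2ccccc2)c(OCc2ccccc2)c(OCc2ccccc2)c1 | intermediate
5 | 4β-(2-ethoxyethoxy)-penta-O-benzyl-epigallocatechin | O[C@@H]1[C@@H](OCCOCC)c2c(OCc3ccccc3)cc(OCc3ccccc3)cc2O[C@@H]1c1cc(OCc2ccccc2)c(OCc2ccccc2)c(OCc2ccccc2)c1 | intermediate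
6 | 3,4,5-tris(benzyloxy)benzoic acid | OC(=O)c1cc(OCc2ccccc2)c(OCc2ccccc2)c(OCc2ccccc2)c1 | starting material
7 | 4β-(2-ethoxyethoxy)-penta-O-benzyl-3-O-(tri-O-benzylgalloyl)epigallocatechin | O=C(O[C@@H]1[C@@H](OCCOCC)c2c(OCc3ccccc3)cc(OCc3ccccc3)cc2O[C@@H]1c1cc(OCc2ccccc2)c(OCc2ccccc2)c(OCc2ccccc2)c1)c1cc(OCc2ccccc2)c(OCc2ccccc2)c(OCc2ccccc2)c1 | intermediate
8 | benzylated dimer, EGC 3-O-gallate-(4β→8)-EC | O=C(O[C@@H]1[C@@H](c2c(OCc7ccccc7)cc(OCc7ccccc7)c3c2O[C@H](c2ccc(OCc7ccccc7)c(OCc7ccccc7)c2)[C@H](O)C3)c2c(OCc7ccccc7)cc(OCc7ccccc7)cc2O[C@@H]1c1cc(OCc7ccccc7)c(OCc7ccccc7)c(OCc7ccccc7)c1)c1cc(OCc7ccccc7)c(OCc7ccccc7)c(OCc7ccccc7)c1 | intermediate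
9 | benzylated trimer, EGC-(4β→8)-EGC 3-O-gallate-(4β→8)-EC | O=C(O[C@@H]1[C@@H](c2c(OCc7ccccc7)cc(OCc7ccccc7)c3c2O[C@H](c2ccc(OCc7ccccc7)c(OCc7ccccc7)c2)[C@H](O)C3)c2c(OCc7ccccc7)cc(OCc7ccccc7)c([C@H]3c4c(OCc7ccccc7)cc(OCc7ccccc7)cc4O[C@H](c4cc(OCc7ccccc7)c(OCc7ccccc7)c(OCc7ccccc7)c4)[C@@H]3O)c2O[C@@H]1c1cc(OCc7ccccc7)c(OCc7ccccc7)c(OCc7ccccc7)c1)c1cc(OCc7ccccc7)c(OCc7ccccc7)c(OCc7ccccc7)c1 | intermediate
10 | 1,3,5-trifluorobenzene | Fc1cc(F)cc(F)c1 | starting material
11 | 1,3-bis(benzyloxy)-5-fluorobenzene | Fc1cc(OCc2ccccc2)cc(OCc2ccccc2)c1 | intermediate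
12 | 1,5-bis(benzyloxy)-2-bromo-3-fluorobenzene | Fc1cc(OCc2ccccc2)cc(OCc2ccccc2)c1Br | intermediate
13 | (S)-4-benzyloxazolidin-2-one | O=C1N[C@@H](Cc2ccccc2)CO1 | starting material
14 | (benzyloxy)acetyl chloride | ClC(=O)COCc1ccccc1 | starting material
15 | (S)-4-benzyl-3-[(benzyloxy)acetyl]oxazolidin-2-one | O=C(COCc1ccccc1)N1[C@@H](Cc2ccccc2)COC1=O | intermediate
16 | 3,4,5-tris(benzyloxy)benzaldehyde | O=Cc1cc(OCc2ccccc2)c(OCc2ccccc2)c(OCc2ccccc2)c1 | starting material
17 | (Z)-dibutylboron enolate of 15 | CCCCB(CCCC)O/C(=C\OCc1ccccc1)N1[C@@H](Cc2ccccc2)COC1=O | intermediate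
18 | dibutylboron aldolate of 19 | CCCCB(CCCC)O[C@H](c1cc(OCc2ccccc2)c(OCc2ccccc2)c(OCc2ccccc2)c1)[C@@H](C(=O)N1[C@@H](Cc2ccccc2)COC1=O)OCc1ccccc1 | intermediate
19 | (2S,3R) syn aldol adduct on the (S)-auxiliary | O[C@H](c1cc(OCc2ccccc2)c(OCc2ccccc2)c(OCc2ccccc2)c1)[C@@H](C(=O)N1[C@@H](Cc2ccccc2)COC1=O)OCc1ccccc1 | intermediate
20 | (2S,3R) Weinreb amide | O[C@H](c1cc(OCc2ccccc2)c(OCc2ccccc2)c(OCc2ccccc2)c1)[C@@H](C(=O)N(C)OC)OCc1ccccc1 | intermediate
21 | (2S,3R)-2-(benzyloxy)-3-hydroxy-3-[3,4,5-tris(benzyloxy)phenyl]propanal | O[C@H](c1cc(OCc2ccccc2)c(OCc2ccccc2)c(OCc2ccccc2)c1)[C@@H](C=O)OCc1ccccc1 | intermediate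
22 | (1R,2S)-2-(benzyloxy)-3,3-dimethoxy-1-[3,4,5-tris(benzyloxy)phenyl]propan-1-ol | O[C@H](c1cc(OCc2ccccc2)c(OCc2ccccc2)c(OCc2ccccc2)c1)[C@@H](C(OC)OC)OCc1ccccc1 | intermediate
23 | (1R,2S) 3,5-bis(benzyloxy)-2-bromophenyl ether of 22 | Brc1c(OCc2ccccc2)cc(OCc2ccccc2)cc1O[C@H](c1cc(OCc2ccccc2)c(OCc2ccccc2)c(OCc2ccccc2)c1)[C@@H](C(OC)OC)OCc1ccccc1 | intermediate
24 | 8-bromo-4β-methoxy-3,5,7,3',4',5'-hexa-O-benzylepigallocatechin | CO[C@H]1c2c(OCc3ccccc3)cc(OCc3ccccc3)c(Br)c2O[C@H](c2cc(OCc3ccccc3)c(OCc3ccccc3)c(OCc3ccccc3)c2)[C@@H]1OCc1ccccc1 | intermediate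
25 | protected 8-bromo tetramer | O=C(O[C@@H]1[C@@H](c2c(OCc7ccccc7)cc(OCc7ccccc7)c3c2O[C@H](c2ccc(OCc7ccccc7)c(OCc7ccccc7)c2)[C@H](O)C3)c2c(OCc7ccccc7)cc(OCc7ccccc7)c([C@H]3c4c(OCc7ccccc7)cc(OCc7ccccc7)c([C@H]5c6c(OCc7ccccc7)cc(OCc7ccccc7)c(Br)c6O[C@H](c6cc(OCc7ccccc7)c(OCc7ccccc7)c(OCc7ccccc7)c6)[C@@H]5OCc7ccccc7)c4O[C@H](c4cc(OCc7ccccc7)c(OCc7ccccc7)c(OCc7ccccc7)c4)[C@@H]3O)c2O[C@@H]1c1cc(OCc7ccccc7)c(OCc7ccccc7)c(OCc7ccccc7)c1)c1cc(OCc7ccccc7)c(OCc7ccccc7)c(OCc7ccccc7)c1 | intermediate
26 | CNP0305998.1 | O=C(O[C@@H]1[C@@H](c2c(O)cc(O)c3c2O[C@H](c2ccc(O)c(O)c2)[C@H](O)C3)c2c(O)cc(O)c([C@H]3c4c(O)cc(O)c([C@H]5c6c(O)cc(O)cc6O[C@H](c6cc(O)c(O)c(O)c6)[C@@H]5O)c4O[C@H](c4cc(O)c(O)c(O)c4)[C@@H]3O)c2O[C@@H]1c1cc(O)c(O)c(O)c1)c1cc(O)c(O)c(O)c1 | target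

## Step count and risks

Total step count: 16. Longest linear sequence: 8 steps (steps 9 to 16). The trimer branch (steps 2 to 6, then 15 and 16) has 7 steps.

**Step 15 (labelled step).**
- Ring closure may be slowed by the bromine on ring A. Capture of the acyclic oxocarbenium ion by hydroxyl groups or arenes of the trimer, or closure onto ring B, could then compete.
- Prolonged acid exposure may also start to scramble the existing interflavan bonds.
- Fallback with known chemistry: the two events are separated. Setting out from 23, the acetal is cyclised alone under high dilution (SnCl4, CH2Cl2, −78 °C) and the 4-methoxyflavan 24 is isolated.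
- 24 is then used as a conventional bromine-capped 4-alkoxyflavan electrophile towards 9 (BF3·OEt2, CH2Cl2, −78 °C), which returns to the route at 25. This fallback makes no compound outside the list (entry F0).

**Step 14.**
- Substitution of the only weakly activated fluoroarene by a hindered secondary alkoxide may be too slow. Base-induced aryne formation or decomposition of the alkoxide could then take over.
- Fallback with reversed polarity, ring A now acting as the nucleophile. Setting out from 22, Dess–Martin oxidation gives (R)-2-(benzyloxy)-3,3-dimethoxy-1-[3,4,5-tris(benzyloxy)phenyl]propan-1-one F1.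
- Chelation-controlled reduction with Zn(BH4)2 gives the anti alcohol (1S,2S)-2-(benzyloxy)-3,3-dimethoxy-1-[3,4,5-tris(benzyloxy)phenyl]propan-1-ol F2.
- Mitsunobu etherification (PPh3, DIAD, toluene, 0 °C) with 3,5-bis(benzyloxy)-2-bromophenol F3 inverts C2 and returns to the route at 23. F3 is made from commercial 3,5-bis(benzyloxy)phenol and NBS.

**Step 6.**
- The uncapped electrophile 5 may condense with itself, and the chain may grow further on the free C8 of product 9. Either process consumes the dimer in oligomer mixtures.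
- Fallback with a capping strategy. Setting out from 5, bromination with NBS (CH2Cl2, −78 to 0 °C) gives 8-bromo-4β-(2-ethoxyethoxy)-penta-O-benzyl-epigallocatechin F4.
- Equimolar coupling of F4 with 8 (BF3·OEt2, CH2Cl2, −78 °C) gives the 8-bromo trimer F5, which can no longer act as a nucleophile.
- Radical hydrodebromination (Bu3SnH, AIBN, toluene, 80 °C), which is compatible with the gallate ester and the benzyl ethers, returns to the route at 9.

Further compounds
F0 | step 15 | none | none
F1 | step 14 | (R)-2-(benzyloxy)-3,3-dimethoxy-1-[3,4,5-tris(benzyloxy)phenyl]propan-1-one | O=C(c1cc(OCc2ccccc2)c(OCc2ccccc2)c(OCc2ccccc2)c1)[C@@H](C(OC)OC)OCc1ccccc1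
F2 | step 14 | (1S,2S)-2-(benzyloxy)-3,3-dimethoxy-1-[3,4,5-tris(benzyloxy)phenyl]propan-1-ol | O[C@@H](c1cc(OCc2ccccc2)c(OCc2ccccc2)c(OCc2ccccc2)c1)[C@@H](C(OC)OC)OCc1ccccc1
F3 | step 14 | 3,5-bis(benzyloxy)-2-bromophenol | Oc1cc(OCc2ccccc2)cc(OCc2ccccc2)c1Br
F4 | step 6 | 8-bromo-4β-(2-ethoxyethoxy)-penta-O-benzyl-epigallocatechin | O[C@@H]1[C@@H](OCCOCC)c2c(OCc3ccccc3)cc(OCc3ccccc3)c(Br)c2O[C@@H]1c1cc(OCc2ccccc2)c(OCc2ccccc2)c(OCc2ccccc2)c1
F5 | step 6 | 8-bromo trimer (9 with bromine at C8 of its top unit) | O=C(O[C@@H]1[C@@H](c2c(OCc7ccccc7)cc(OCc7ccccc7)c3c2O[C@H](c2ccc(OCc7ccccc7)c(OCc7ccccc7)c2)[C@H](O)C3)c2c(OCc7ccccc7)cc(OCc7ccccc7)c([C@H]3c4c(OCc7ccccc7)cc(OCc7ccccc7)c(Br)c4O[C@H](c4cc(OCc7ccccc7)c(OCc7ccccc7)c(OCc7ccccc7)c4)[C@@H]3O)c2O[C@@H]1c1cc(OCc7ccccc7)c(OCc7ccccc7)c(OCc7ccccc7)c1)c1cc(OCc7ccccc7)c(OCc7ccccc7)c(OCc7ccccc7)c1
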